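3 final yields of G are asked, one per flask, and I reckon a ceiling for them from a single frozen rate.

| flask | J | Z | remark | time |
|---|---|---|---|---|
| beta | 1.3 × 10⁻⁴ M | 1.5 equiv | run made earlier |  |
| spring | 2.0 × 10⁻⁴ M | 1.50 equiv |  | 8.0 min |
| winter | 2.0 × 10⁻⁴ M | 2.50 equiv |  | 8.0 min |
| autumn | 2.0 × 10⁻⁴ M | 4.00 equiv |  | 8.0 min |

beta run (percent of the J charged)

| time / min | G / % | X / % |
|---|---|---|
| 0.250 | 0 | 1.3 |
| 0.333 | 0.2 | 1.1 |
| 0.500 | 0 | 3.7 |
| 0.833 | 2.0 | 6.3 |
| 1.33 | 6.6 | 8.9 |
| 2.00 | 12.3 | 12.0 |
| 3.00 | 21.5 | 16.0 |

(readings scatter by 0.5 percentage points)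

* final G, as a percentage of the J charged, for each flask in turn (spring, winter, autumn)

- solid, in amounts per volume of the solution: J
- the earlier runs were read with a standard deviation of 0.5 percentage points
- at the start none of J is in solution

My bench rule here: when the sum of products climbs in a straight line from a solid, freeze its slope. In the beta run, X plus G rises steadily from 1.33 min to 3.00 min, so I read a feed rate, the concentration of J appearing as X plus G per minute, of 1.71 × 10⁻⁵ M/min. Frozen, it passes 68.5% of the new charge in 8.0 min, and on this reckoning that is my ceiling for G.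

Each G costs two Z, so I compare that demand with the Z charged. The ratio is 0.913 in spring, 0.548 in winter and 0.343 in autumn. Spring stands nearest to 1 but under it, so on this reckoning the frozen feed leaves some Z in spring at 8.0 min. By its charge, though, Z is the limiting reagent in spring: 1.50 equiv at two Z per G allows 0.750 G per J charged.

The border lies in the loading, which is 1.54 times the beta loading. If the feed rate grows with the charge, the whole spring charge passes before 8.0 min, and its demand of two Z per J exceeds the 1.50 equiv charged.

The forecast says 53%, 62% and 66%, and its ground is “so I take this absolute rate as unchanged at the higher loading”. My reckoning gives a ceiling, not these numbers.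

The simulation gives G at 43.0% in spring, 64.5% in winter and 69.4% in autumn.

    E + Z → X (k = 63.0 /M/s)
    X ⇌ L (K = 2.40, k = 0.00220 /s)
    J ⇌ E, rate k3*(cs3 - [E]) while solid is left; crystals form when [E] > cs3 (solubility = 0.110 mM, k = 0.00940 /s)
    Z + X → D (k = 41.0 /M/s)
    Z + X → G (k = 100 /M/s)

Spring has 7.7% of its Z left at 8.00 min, with 22.2% of its charge standing as E. The frozen feed rate gives 34.3% of the charge as X plus G at 4.00 min. Spring holds 39.1% at that time, and winter, with the same charge of J and more Z, holds 52.3%.

(The earlier runs and the new flask were computed on assumed constants, and the scatter is random.)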